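O1, C2, C3, C3a–C7a = inner dihydrobenzofuran (benzene ring B); primed locants = outer dihydrobenzofuran (benzene ring C); O1'', C2''–C5'' = oxolane. The last disconnections are two aryl benzyl ethers and three primary TIPS ethers; before that, all three oxygen heterocycles are opened at once at O1–C7a, O1'–C7a' (aryl bromides) and O1''–C5'' (primary tosylate), giving one acyclic triol.
Enabling feature: each ring oxygen sits on a benzylic CH (C2, C2', C2'') that is an aldol carbinol, and each lies three carbons from exactly one carbon it can reach in a five-membered closure: C7a and C7a' (each flanked by the C7/C7' methoxy group and the C3a/C3a' chain) and C5''. The primary oxygens on the C3, C3' and C3'' CH2 groups are silyl-blocked, so three non-crossing closures are programmed.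
The chain comes from three auxiliary-controlled aldol reactions: C2'–C3' (syn) and C2–C3 (syn, antipodal auxiliary) with one linchpin, 2-(2-bromo-5-cyano-3-methoxyphenyl)acetyl chloride, used twice (nitrile = latent aldehyde for the next aldol), then C2''–C3'' (anti) with a succinate imide whose C4'' centre comes from a Stobbe condensation and asymmetric hydrogenation.
Ring order: no heterocycle exists before the key step; there the oxolane closes first (SN2), then the dihydrofuran rings on rings C and B (copper-catalysed O-arylation). The syn units give the trans dihydrobenzofurans and the anti unit gives the all-cis oxolane.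

Key step: step 25

Remark: Ar = 4-(benzyloxy)-3-methoxyphenyl; TIPSO, TESO, TMSO = triisopropyl-, triethyl-, trimethylsilyloxy; RC = aryl group of 21 (bond in place of CHO); RB = aryl group of 28 (bond in place of CHO); (S,S)-Et-DuPHOS is assumed to give the (R) acid in step 17, otherwise its mirror image is used.

Step 1
Reactants: 1 4-amino-3-methoxybenzonitrile
Product: 2 4-amino-3-iodo-5-methoxybenzonitrile
Conditions: NIS, DMF, 0 → 25 °C
Reagents that add atoms: N-iodosuccinimide, O=C1CCC(=O)N1I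
Why: Electrophilic aromatic iodination; the amino group directs to its only free ortho position (para is held by the nitrile), which is the future C3a.

Step 2
Reactants: 2 4-amino-3-iodo-5-methoxybenzonitrile
Product: 3 4-bromo-3-iodo-5-methoxybenzonitrile
Conditions: t-BuONO, CuBr2, MeCN, 0 → 60 °C
Reagents that add atoms: copper dibromide, Br[Cu]Br
Why: Sandmeyer-type bromodediazoniation: diazotisation by the alkyl nitrite and bromine-atom transfer from CuBr2 to the aryl radical place bromine on the future C7a without touching the C–I bond.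

Step 3
Reactants: 3 4-bromo-3-iodo-5-methoxybenzonitrile; 4 (2-tert-butoxy-2-oxoethyl)zinc bromide
Product: 5 tert-butyl 2-(2-bromo-5-cyano-3-methoxyphenyl)acetate
Conditions: Pd2(dba)3 (cat.), XPhos (cat.), THF, 25 °C
Reagents that add atoms: none
Why: Negishi coupling of a Reformatsky reagent; zerovalent palladium adds oxidatively to the C–I bond far faster than to the C–Br bond, so only the future C3a is alkylated.

Step 4
Reactants: 5 tert-butyl 2-(2-bromo-5-cyano-3-methoxyphenyl)acetate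
Product: 6 2-(2-bromo-5-cyano-3-methoxyphenyl)acetic acid
Conditions: CF3CO2H, CH2Cl2, 25 °C
Reagents that add atoms: none
Why: Acidolysis of a tert-butyl ester through the tert-butyl cation (loss of isobutene); nitrile, aryl bromide and methyl ether are inert.

Step 5
Reactants: 6 2-(2-bromo-5-cyano-3-methoxyphenyl)acetic acid
Product: 7 2-(2-bromo-5-cyano-3-methoxyphenyl)acetyl chloride
Conditions: (COCl)2, DMF (cat.), CH2Cl2, 0 → 25 °C; evaporation, used crude in two portions
Reagents that add atoms: oxalyl chloride, O=C(Cl)C(=O)Cl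
Why: Acid chloride formation through the Vilsmeier-type chloroiminium catalyst; the by-products are gases, so one batch of the activated linchpin serves both acylations, and nitrile, aryl bromide and methyl ether are inert.

Step 6
Reactants: 7 2-(2-bromo-5-cyano-3-methoxyphenyl)acetyl chloride; 8 (S)-4-benzyloxazolidin-2-one
Product: 10 (S)-4-benzyl-3-[2-(2-bromo-5-cyano-3-methoxyphenyl)acetyl]oxazolidin-2-one, via lithium (S)-oxazolidinide 9 (not isolated)
Conditions: 8, n-BuLi, THF, −78 °C; then 7, −78 → 0 °C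
Reagents that add atoms: none
Why: N-acylation of a lithiated oxazolidinone by an acid chloride (addition–elimination at the acyl carbon); the amide anion is formed completely before 7 is added, so n-BuLi never meets the aryl bromide or the nitrile.

Step 7
Reactants: 7 2-(2-bromo-5-cyano-3-methoxyphenyl)acetyl chloride; 11 (R)-4-benzyloxazolidin-2-one
Product: 13 (R)-4-benzyl-3-[2-(2-bromo-5-cyano-3-methoxyphenyl)acetyl]oxazolidin-2-one, via lithium (R)-oxazolidinide 12 (not isolated)
Conditions: 11, n-BuLi, THF, −78 °C; then 7, −78 → 0 °C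
Reagents that add atoms: none
Why: Same N-acylation of a lithiated oxazolidinone as in step 6, with the second portion of 7, giving the antipodal imide for the inner unit.

Step 8
Reactants: 10 (S)-imide of the linchpin acid; 14 4-(benzyloxy)-3-methoxybenzaldehyde
Product: 16 (4S)-4-benzyl-3-[(2S,3S)-2-(2-bromo-5-cyano-3-methoxyphenyl)-3-hydroxy-3-Ar-propanoyl]oxazolidin-2-one, via Z-dibutylboron enolate 15 (not isolated)
Conditions: n-Bu2BOTf, i-Pr2NEt, CH2Cl2, 0 °C; 14, −78 → 0 °C; then H2O2, MeOH, aq. NaH2PO4/Na2HPO4 buffer, 0 °C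
Reagents that add atoms: none
Why: Evans syn-aldol reaction: the Z-boron enolate adds through a Zimmerman–Traxler chair on the enolate face away from the auxiliary benzyl group, which sets C3' and C2' as the syn pair (2S,3S in the imide).

Step 9
Reactants: 16 syn-aldol imide of the outer unit
Product: 17 4-bromo-3-[(2R,3S)-1,3-dihydroxy-3-Ar-propan-2-yl]-5-methoxybenzonitrile
Conditions: NaBH4, THF/H2O (3:1), 0 → 25 °C
Reagents that add atoms: none
Why: Borohydride reduction of the activated N-acyl oxazolidinone carbonyl gives the primary alcohol (future CH2OH on C3') and frees the auxiliary; no stereocentre is touched.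

Step 10
Reactants: 17 outer-unit diol
Product: 19 4-bromo-3-[(2R,3S)-3-Ar-3-(TESO)-1-(TIPSO)propan-2-yl]-5-methoxybenzonitrile, via primary TIPS ether 18 (not isolated)
Conditions: i-Pr3SiCl, imidazole, DMF, 0 °C; then Et3SiCl, 25 °C
Reagents that add atoms: triisopropylsilyl chloride, CC(C)[Si](Cl)(C(C)C)C(C)C; triethylsilyl chloride, CC[Si](Cl)(CC)CC
Why: Silylation under steric control: the bulky TIPS chloride reacts only at the primary hydroxyl, after which the smaller TES chloride caps the benzylic hydroxyl as an ether that can later be removed without loss of TIPS.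

Step 11
Reactants: 19 bis-silylated outer-unit nitrile
Product: 21 4-bromo-3-[(2R,3S)-3-Ar-3-(TESO)-1-(TIPSO)propan-2-yl]-5-methoxybenzaldehyde, via N-aluminio aldimine 20 (not isolated)
Conditions: i-Bu2AlH, toluene, −78 °C; then aq. potassium sodium tartrate, SiO2, 25 °C
Reagents that add atoms: water, O
Why: Partial reduction of a nitrile: one hydride transfer from i-Bu2AlH gives an N-aluminio aldimine that persists at low temperature and is hydrolysed to the aldehyde on work-up.

Step 12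
Reactants: 13 (R)-imide of the linchpin acid; 21 ring C aldehyde
Product: 23 (4R)-4-benzyl-3-[(2R,3R)-2-(2-bromo-5-cyano-3-methoxyphenyl)-3-hydroxy-3-RC-propanoyl]oxazolidin-2-one, via Z-dibutylboron enolate 22 (not isolated)
Conditions: n-Bu2BOTf, i-Pr2NEt, CH2Cl2, 0 °C; 21, −78 → 0 °C; then H2O2, MeOH, aq. NaH2PO4/Na2HPO4 buffer, 0 °C
Reagents that add atoms: none
Why: Evans syn-aldol reaction with the antipodal auxiliary: the same chair transition state, now on the opposite enolate face, sets C3 and C2 as the syn pair (2R,3R in the imide), and the remote centres of 21 have no say.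

Step 13
Reactants: 23 syn-aldol imide of the inner unit
Product: 24 4-bromo-3-[(2S,3R)-1,3-dihydroxy-3-RC-propan-2-yl]-5-methoxybenzonitrile
Conditions: NaBH4, THF/H2O (3:1), 0 → 25 °C
Reagents that add atoms: none
Why: Borohydride reduction of the N-acyl oxazolidinone to the primary alcohol (future CH2OH on C3) with release of the auxiliary; silyl ethers and aryl bromides are inert.

Step 14
Reactants: 24 inner-unit diol
Product: 26 4-bromo-3-[(2S,3R)-3-RC-3-(TESO)-1-(TIPSO)propan-2-yl]-5-methoxybenzonitrile, via primary TIPS ether 25 (not isolated)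
Conditions: i-Pr3SiCl, imidazole, DMF, 0 °C; then Et3SiCl, 25 °C
Reagents that add atoms: triisopropylsilyl chloride, CC(C)[Si](Cl)(C(C)C)C(C)C; triethylsilyl chloride, CC[Si](Cl)(CC)CC
Why: Sterically controlled silylation as in step 10: TIPS on the primary oxygen, then TES on the benzylic oxygen.

Step 15
Reactants: 26 bis-silylated two-unit nitrile
Product: 28 4-bromo-3-[(2S,3R)-3-RC-3-(TESO)-1-(TIPSO)propan-2-yl]-5-methoxybenzaldehyde, via N-aluminio aldimine 27 (not isolated)
Conditions: i-Bu2AlH, toluene, −78 °C; then aq. potassium sodium tartrate, SiO2, 25 °C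
Reagents that add atoms: water, O
Why: Partial reduction of the nitrile to the aldimine and hydrolysis, as in step 11.

Step 16
Reactants: 14 4-(benzyloxy)-3-methoxybenzaldehyde; 29 di-tert-butyl succinate
Product: 30 (E)-4-Ar-3-(tert-butoxycarbonyl)but-3-enoic acid
Conditions: KOt-Bu, t-BuOH, 80 °C; then aq. HCl
Reagents that add atoms: none
Why: Stobbe condensation: aldol addition, lactonisation to a paraconic ester and E1cB ring opening give the alkylidene succinic half-ester with the free acid on the CH2 side.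

Step 17
Reactants: 30 Stobbe half-ester
Product: 31 (3R)-4-Ar-3-(tert-butoxycarbonyl)butanoic acid
Conditions: H2 (5 bar), [Rh(cod)((S,S)-Et-DuPHOS)]BF4 (cat.), MeOH, 25 °C
Reagents that add atoms: none
Why: Asymmetric hydrogenation of an itaconate-type half-ester: the substrate chelates rhodium through alkene and carboxylate, and the chiral bisphospholane fixes the face of hydrogen delivery, which sets the future C4'' as R.

Step 18
Reactants: 31 (3R)-succinic half-ester; 11 (R)-4-benzyloxazolidin-2-one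
Product: 33 (4R)-4-benzyl-3-[(3R)-4-Ar-3-(tert-butoxycarbonyl)butanoyl]oxazolidin-2-one, via mixed pivalic anhydride 32 (not isolated)
Conditions: t-BuCOCl, Et3N, THF, −20 °C; then LiCl, 11, 25 °C
Reagents that add atoms: none
Why: N-acylation through a mixed anhydride: the LiCl-activated oxazolidinone attacks the unhindered butanoyl carbonyl and not the pivaloyl one, and since no hydrogen chloride is generated the acid-labile tert-butyl ester is untouched.

Step 19
Reactants: 33 succinate imide; 28 ring B aldehyde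
Product: 34 (4R)-4-benzyl-3-[(2S,3R)-2-[(2R)-1-tert-butoxy-1-oxo-3-Ar-propan-2-yl]-3-RB-3-(TMSO)propanoyl]oxazolidin-2-one
Conditions: MgCl2 (cat.), Et3N, Me3SiCl, EtOAc, 25 °C
Reagents that add atoms: chlorotrimethylsilane, C[Si](C)(C)Cl
Why: Magnesium-halide-catalysed anti-aldol reaction of an N-acyl oxazolidinone: the chelated Z-magnesium enolate reacts through a boat-like transition state on the face away from the auxiliary benzyl group and the aldolate is trapped as its TMS ether, which sets C3'' and C2'' anti to each other under auxiliary control.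

Step 20
Reactants: 34 anti-aldol imide
Product: 35 tert-butyl (2R,3R,4R)-2-(Ar-methyl)-3-(hydroxymethyl)-4-RB-4-(TMSO)butanoate
Conditions: LiBH4, THF, H2O (1 equiv), 0 °C
Reagents that add atoms: none
Why: Chemoselective hydride reduction: LiBH4 reduces the imide carbonyl much faster than the hindered tert-butyl ester, giving the future CH2OH on C3'' and releasing the auxiliary.

Step 21
Reactants: 35 hydroxy ester
Product: 36 tert-butyl (2R,3R,4R)-2-(Ar-methyl)-4-RB-3-[(TIPSO)methyl]-4-(TMSO)butanoate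
Conditions: i-Pr3SiCl, imidazole, DMF, 25 °C
Reagents that add atoms: triisopropylsilyl chloride, CC(C)[Si](Cl)(C(C)C)C(C)C
Why: Silylation of the only free hydroxyl, which blocks the primary oxygen that could otherwise close a competing oxolane.

Step 22
Reactants: 36 fully silylated tert-butyl ester
Product: 37 (2R,3R,4R)-2-(Ar-methyl)-4-RB-3-[(TIPSO)methyl]-4-(TMSO)butan-1-ol
Conditions: i-Bu2AlH, CH2Cl2, −78 → 0 °C
Reagents that add atoms: none
Why: Hydride reduction of the ester to the primary alcohol that is the future C5''; silyl ethers and aryl bromides are inert to i-Bu2AlH.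

Step 23
Reactants: 37 primary alcohol
Product: 38 (2R,3R,4R)-2-(Ar-methyl)-4-RB-3-[(TIPSO)methyl]-4-(TMSO)butyl 4-methylbenzenesulfonate
Conditions: TsCl, Et3N, DMAP (cat.), CH2Cl2, 0 °C
Reagents that add atoms: 4-toluenesulfonyl chloride, Cc1ccc(cc1)S(Cl)(=O)=O
Why: Sulfonylation of the only free hydroxyl turns C5'' into an SN2 electrophile.

Step 24
Reactants: 38 tosylate
Product: 39 triol tosylate (38 with the TMS ether and both TES ethers replaced by OH), used at once
Conditions: HF·pyridine, pyridine, THF, 0 °C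
Reagents that add atoms: none
Why: Sterically controlled desilylation: buffered HF·pyridine cleaves the secondary TES and TMS ethers much faster than the primary TIPS ethers, freeing the three nucleophilic oxygens.

Step 25
Reactants: 39 triol tosylate
Product: 41 target as tris-TIPS ether and bis-benzyl ether, via oxolane diol 40 (not isolated)
Conditions: CuI (cat.), 3,4,7,8-tetramethyl-1,10-phenanthroline (cat.), Cs2CO3, toluene, 110 °C, high dilution
Reagents that add atoms: none
Why: Caesium carbonate generates the three benzylic alkoxides; the C2''-alkoxide displaces the primary tosylate (SN2, 5-exo-tet) to give the oxolane 40, and each of the other two alkoxides, bound to monovalent copper, brings the metal next to its own C–Br bond so that oxidative addition (to trivalent copper) and C(aryl)–O reductive elimination close O1–C7a on ring B and O1'–C7a' on ring C as five-membered rings. The closest known reaction type is the copper-catalysed intramolecular O-arylation (Ullmann etherification) of 2-(2-haloaryl)-1-arylethanols to trans-2-aryl-2,3-dihydrobenzofurans, run here twice in the same flask as a Williamson cyclisation. No stereocentre is formed: the C–O bonds at C2, C2' and C2'' stay intact (retention), so the two syn-aldol units become the trans dihydrobenzofurans and the anti unit becomes the all-cis oxolane. The step needs each alkoxide to close only its own ring and no primary oxygen to compete; this is secured because each alkoxide is three carbons from a single electrophilic carbon (the bromide of the neighbouring ring is para to its chain and out of reach), because the three primary hydroxyls are TIPS-blocked, and because high dilution disfavours intermolecular coupling.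

Step 26
Reactants: 41 protected target
Product: 42 target as bis-benzyl ether
Conditions: n-Bu4NF, THF, 25 °C
Reagents that add atoms: none
Why: Fluoride-induced desilylation (strong Si–F bond) frees the three primary alcohols; benzyl ethers and the three rings are inert.

Step 27
Reactants: 42 bis-benzyl ether
Product: 43 target, CNP0395728.1
Conditions: H2 (1 bar), Pd/C, EtOAc/MeOH, 25 °C
Reagents that add atoms: none
Why: Catalytic hydrogenolysis of the two aryl benzyl ethers; under neutral conditions at ambient pressure the benzylic C–O bonds of the rings are expected to react far more slowly.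

Compound list
1 | 4-amino-3-methoxybenzonitrile | COc1cc(C#N)ccc1N | starting material
2 | 4-amino-3-iodo-5-methoxybenzonitrile | COc1cc(C#N)cc(I)c1N | intermediate
3 | 4-bromo-3-iodo-5-methoxybenzonitrile | COc1cc(C#N)cc(I)c1Br | intermediate
4 | (2-tert-butoxy-2-oxoethyl)zinc bromide (Reformatsky reagent, THF solution) | CC(C)(C)OC(=O)C[Zn]Br | starting material
5 | tert-butyl 2-(2-bromo-5-cyano-3-methoxyphenyl)acetate | COc1cc(C#N)cc(CC(=O)OC(C)(C)C)c1Br | intermediate
6 | 2-(2-bromo-5-cyano-3-methoxyphenyl)acetic acid (linchpin acid) | COc1cc(C#N)cc(CC(=O)O)c1Br | intermediate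
7 | 2-(2-bromo-5-cyano-3-methoxyphenyl)acetyl chloride (linchpin acid chloride) | COc1cc(C#N)cc(CC(=O)Cl)c1Br | intermediate
8 | (S)-4-benzyloxazolidin-2-one | O=C1N[C@@H](Cc2ccccc2)CO1 | starting material
9 | lithium salt of (S)-4-benzyloxazolidin-2-one (N-lithio) | O=C1N([Li])[C@@H](Cc2ccccc2)CO1 | intermediate
10 | (S)-4-benzyl-3-[2-(2-bromo-5-cyano-3-methoxyphenyl)acetyl]oxazolidin-2-one | COc1cc(C#N)cc(CC(=O)N2[C@@H](Cc3ccccc3)COC2=O)c1Br | intermediate
11 | (R)-4-benzyloxazolidin-2-one | O=C1N[C@H](Cc2ccccc2)CO1 | starting material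
12 | lithium salt of (R)-4-benzyloxazolidin-2-one (N-lithio) | O=C1N([Li])[C@H](Cc2ccccc2)CO1 | intermediate
13 | (R)-4-benzyl-3-[2-(2-bromo-5-cyano-3-methoxyphenyl)acetyl]oxazolidin-2-one | COc1cc(C#N)cc(CC(=O)N2[C@H](Cc3ccccc3)COC2=O)c1Br | intermediate
14 | 4-(benzyloxy)-3-methoxybenzaldehyde | COc1cc(C=O)ccc1OCc1ccccc1 | starting material
15 | Z-dibutylboron enolate of 10 | CCCCB(CCCC)O/C(=C\c1cc(C#N)cc(OC)c1Br)N1[C@@H](Cc2ccccc2)COC1=O | intermediate
16 | (4S)-4-benzyl-3-[(2S,3S)-2-(2-bromo-5-cyano-3-methoxyphenyl)-3-hydroxy-3-Ar-propanoyl]oxazolidin-2-one (syn aldol) | O=C(N1[C@@H](Cc2ccccc2)COC1=O)[C@@H](c1cc(C#N)cc(OC)c1Br)[C@H](O)c1ccc(OCc2ccccc2)c(OC)c1 | intermediate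
17 | 4-bromo-3-[(2R,3S)-1,3-dihydroxy-3-Ar-propan-2-yl]-5-methoxybenzonitrile | N#Cc1cc(OC)c(Br)c(c1)[C@H](CO)[C@H](O)c1ccc(OCc2ccccc2)c(OC)c1 | intermediate
18 | 4-bromo-3-[(2R,3S)-3-hydroxy-3-Ar-1-(TIPSO)propan-2-yl]-5-methoxybenzonitrile | N#Cc1cc(OC)c(Br)c(c1)[C@H](CO[Si](C(C)C)(C(C)C)C(C)C)[C@H](O)c1ccc(OCc2ccccc2)c(OC)c1 | intermediate
19 | 4-bromo-3-[(2R,3S)-3-Ar-3-(TESO)-1-(TIPSO)propan-2-yl]-5-methoxybenzonitrile | N#Cc1cc(OC)c(Br)c(c1)[C@H](CO[Si](C(C)C)(C(C)C)C(C)C)[C@H](O[Si](CC)(CC)CC)c1ccc(OCc2ccccc2)c(OC)c1 | intermediate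
20 | N-(diisobutylaluminio)aldimine derived from 19 | CC(C)C[Al](CC(C)C)N=Cc1cc(OC)c(Br)c(c1)[C@H](CO[Si](C(C)C)(C(C)C)C(C)C)[C@H](O[Si](CC)(CC)CC)c1ccc(OCc2ccccc2)c(OC)c1 | intermediate
21 | 4-bromo-3-[(2R,3S)-3-Ar-3-(TESO)-1-(TIPSO)propan-2-yl]-5-methoxybenzaldehyde (ring C aldehyde) | O=Cc1cc(OC)c(Br)c(c1)[C@H](CO[Si](C(C)C)(C(C)C)C(C)C)[C@H](O[Si](CC)(CC)CC)c1ccc(OCc2ccccc2)c(OC)c1 | intermediate
22 | Z-dibutylboron enolate of 13 | CCCCB(CCCC)O/C(=C\c1cc(C#N)cc(OC)c1Br)N1[C@H](Cc2ccccc2)COC1=O | intermediate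
23 | (4R)-4-benzyl-3-[(2R,3R)-2-(2-bromo-5-cyano-3-methoxyphenyl)-3-hydroxy-3-RC-propanoyl]oxazolidin-2-one (syn aldol) | O=C(N1[C@H](Cc2ccccc2)COC1=O)[C@H](c1cc(C#N)cc(OC)c1Br)[C@@H](O)c1cc(OC)c(Br)c(c1)[C@H](CO[Si](C(C)C)(C(C)C)C(C)C)[C@H](O[Si](CC)(CC)CC)c1ccc(OCc2ccccc2)c(OC)c1 | intermediate
24 | 4-bromo-3-[(2S,3R)-1,3-dihydroxy-3-RC-propan-2-yl]-5-methoxybenzonitrile | N#Cc1cc(OC)c(Br)c(c1)[C@@H](CO)[C@@H](O)c1cc(OC)c(Br)c(c1)[C@H](CO[Si](C(C)C)(C(C)C)C(C)C)[C@H](O[Si](CC)(CC)CC)c1ccc(OCc2ccccc2)c(OC)c1 | intermediate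
25 | 4-bromo-3-[(2S,3R)-3-hydroxy-3-RC-1-(TIPSO)propan-2-yl]-5-methoxybenzonitrile | N#Cc1cc(OC)c(Br)c(c1)[C@@H](CO[Si](C(C)C)(C(C)C)C(C)C)[C@@H](O)c1cc(OC)c(Br)c(c1)[C@H](CO[Si](C(C)C)(C(C)C)C(C)C)[C@H](O[Si](CC)(CC)CC)c1ccc(OCc2ccccc2)c(OC)c1 | intermediate
26 | 4-bromo-3-[(2S,3R)-3-RC-3-(TESO)-1-(TIPSO)propan-2-yl]-5-methoxybenzonitrile | N#Cc1cc(OC)c(Br)c(c1)[C@@H](CO[Si](C(C)C)(C(C)C)C(C)C)[C@@H](O[Si](CC)(CC)CC)c1cc(OC)c(Br)c(c1)[C@H](CO[Si](C(C)C)(C(C)C)C(C)C)[C@H](O[Si](CC)(CC)CC)c1ccc(OCc2ccccc2)c(OC)c1 | intermediate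
27 | N-(diisobutylaluminio)aldimine derived from 26 | CC(C)C[Al](CC(C)C)N=Cc1cc(OC)c(Br)c(c1)[C@@H](CO[Si](C(C)C)(C(C)C)C(C)C)[C@@H](O[Si](CC)(CC)CC)c1cc(OC)c(Br)c(c1)[C@H](CO[Si](C(C)C)(C(C)C)C(C)C)[C@H](O[Si](CC)(CC)CC)c1ccc(OCc2ccccc2)c(OC)c1 | intermediate
28 | 4-bromo-3-[(2S,3R)-3-RC-3-(TESO)-1-(TIPSO)propan-2-yl]-5-methoxybenzaldehyde (ring B aldehyde) | O=Cc1cc(OC)c(Br)c(c1)[C@@H](CO[Si](C(C)C)(C(C)C)C(C)C)[C@@H](O[Si](CC)(CC)CC)c1cc(OC)c(Br)c(c1)[C@H](CO[Si](C(C)C)(C(C)C)C(C)C)[C@H](O[Si](CC)(CC)CC)c1ccc(OCc2ccccc2)c(OC)c1 | intermediate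
29 | di-tert-butyl succinate | CC(C)(C)OC(=O)CCC(=O)OC(C)(C)C | starting material
30 | (E)-4-Ar-3-(tert-butoxycarbonyl)but-3-enoic acid | OC(=O)C/C(=C\c1ccc(OCc2ccccc2)c(OC)c1)C(=O)OC(C)(C)C | intermediate
31 | (3R)-4-Ar-3-(tert-butoxycarbonyl)butanoic acid | OC(=O)C[C@@H](Cc1ccc(OCc2ccccc2)c(OC)c1)C(=O)OC(C)(C)C | intermediate
32 | mixed pivalic anhydride of 31 | CC(C)(C)C(=O)OC(=O)C[C@@H](Cc1ccc(OCc2ccccc2)c(OC)c1)C(=O)OC(C)(C)C | intermediate
33 | (4R)-4-benzyl-3-[(3R)-4-Ar-3-(tert-butoxycarbonyl)butanoyl]oxazolidin-2-one | O=C(C[C@@H](Cc1ccc(OCc2ccccc2)c(OC)c1)C(=O)OC(C)(C)C)N1[C@H](Cc2ccccc2)COC1=O | intermediate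
34 | (4R)-4-benzyl-3-[(2S,3R)-2-[(2R)-1-tert-butoxy-1-oxo-3-Ar-propan-2-yl]-3-RB-3-(TMSO)propanoyl]oxazolidin-2-one (anti aldol) | O=C(N1[C@H](Cc2ccccc2)COC1=O)[C@@H]([C@@H](Cc1ccc(OCc2ccccc2)c(OC)c1)C(=O)OC(C)(C)C)[C@@H](O[Si](C)(C)C)c1cc(OC)c(Br)c(c1)[C@@H](CO[Si](C(C)C)(C(C)C)C(C)C)[C@@H](O[Si](CC)(CC)CC)c1cc(OC)c(Br)c(c1)[C@H](CO[Si](C(C)C)(C(C)C)C(C)C)[C@H](O[Si](CC)(CC)CC)c1ccc(OCc2ccccc2)c(OC)c1 | intermediate
35 | tert-butyl (2R,3R,4R)-2-(Ar-methyl)-3-(hydroxymethyl)-4-RB-4-(TMSO)butanoate | OC[C@@H]([C@@H](Cc1ccc(OCc2ccccc2)c(OC)c1)C(=O)OC(C)(C)C)[C@@H](O[Si](C)(C)C)c1cc(OC)c(Br)c(c1)[C@@H](CO[Si](C(C)C)(C(C)C)C(C)C)[C@@H](O[Si](CC)(CC)CC)c1cc(OC)c(Br)c(c1)[C@H](CO[Si](C(C)C)(C(C)C)C(C)C)[C@H](O[Si](CC)(CC)CC)c1ccc(OCc2ccccc2)c(OC)c1 | intermediate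
36 | tert-butyl (2R,3R,4R)-2-(Ar-methyl)-4-RB-3-[(TIPSO)methyl]-4-(TMSO)butanoate | CC(C)[Si](C(C)C)(C(C)C)OC[C@@H]([C@@H](Cc1ccc(OCc2ccccc2)c(OC)c1)C(=O)OC(C)(C)C)[C@@H](O[Si](C)(C)C)c1cc(OC)c(Br)c(c1)[C@@H](CO[Si](C(C)C)(C(C)C)C(C)C)[C@@H](O[Si](CC)(CC)CC)c1cc(OC)c(Br)c(c1)[C@H](CO[Si](C(C)C)(C(C)C)C(C)C)[C@H](O[Si](CC)(CC)CC)c1ccc(OCc2ccccc2)c(OC)c1 | intermediate
37 | (2R,3R,4R)-2-(Ar-methyl)-4-RB-3-[(TIPSO)methyl]-4-(TMSO)butan-1-ol | CC(C)[Si](C(C)C)(C(C)C)OC[C@@H]([C@@H](Cc1ccc(OCc2ccccc2)c(OC)c1)CO)[C@@H](O[Si](C)(C)C)c1cc(OC)c(Br)c(c1)[C@@H](CO[Si](C(C)C)(C(C)C)C(C)C)[C@@H](O[Si](CC)(CC)CC)c1cc(OC)c(Br)c(c1)[C@H](CO[Si](C(C)C)(C(C)C)C(C)C)[C@H](O[Si](CC)(CC)CC)c1ccc(OCc2ccccc2)c(OC)c1 | intermediate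
38 | (2R,3R,4R)-2-(Ar-methyl)-4-RB-3-[(TIPSO)methyl]-4-(TMSO)butyl 4-methylbenzenesulfonate | CC(C)[Si](C(C)C)(C(C)C)OC[C@@H]([C@@H](Cc1ccc(OCc2ccccc2)c(OC)c1)COS(=O)(=O)c1ccc(C)cc1)[C@@H](O[Si](C)(C)C)c1cc(OC)c(Br)c(c1)[C@@H](CO[Si](C(C)C)(C(C)C)C(C)C)[C@@H](O[Si](CC)(CC)CC)c1cc(OC)c(Br)c(c1)[C@H](CO[Si](C(C)C)(C(C)C)C(C)C)[C@H](O[Si](CC)(CC)CC)c1ccc(OCc2ccccc2)c(OC)c1 | intermediate
39 | triol tosylate: 38 with the TMS ether and both TES ethers replaced by OH (three free benzylic hydroxyls, three primary TIPS ethers, two aryl bromides) | CC(C)[Si](C(C)C)(C(C)C)OC[C@@H]([C@@H](Cc1ccc(OCc2ccccc2)c(OC)c1)COS(=O)(=O)c1ccc(C)cc1)[C@@H](O)c1cc(OC)c(Br)c(c1)[C@@H](CO[Si](C(C)C)(C(C)C)C(C)C)[C@@H](O)c1cc(OC)c(Br)c(c1)[C@H](CO[Si](C(C)C)(C(C)C)C(C)C)[C@H](O)c1ccc(OCc2ccccc2)c(OC)c1 | intermediate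
40 | oxolane diol: (2R,3R,4R)-4-(Ar-methyl)-3-[(TIPSO)methyl]oxolane carrying at C2 the dibromo aryl chain of 39 with both benzylic hydroxyls free | COc1cc(C[C@H]2CO[C@@H](c3cc(OC)c(Br)c(c3)[C@@H](CO[Si](C(C)C)(C(C)C)C(C)C)[C@@H](O)c3cc(OC)c(Br)c(c3)[C@H](CO[Si](C(C)C)(C(C)C)C(C)C)[C@H](O)c3ccc(OCc4ccccc4)c(OC)c3)[C@H]2CO[Si](C(C)C)(C(C)C)C(C)C)ccc1OCc1ccccc1 | intermediate
41 | target as tris-TIPS ether (three primary oxygens) and bis-benzyl ether (two phenolic oxygens) | COc1cc(C[C@H]2CO[C@@H](c3cc(OC)c4c(c3)[C@@H](CO[Si](C(C)C)(C(C)C)C(C)C)[C@H](c3cc(OC)c5c(c3)[C@H](CO[Si](C(C)C)(C(C)C)C(C)C)[C@@H](c3ccc(OCc6ccccc6)c(OC)c3)O5)O4)[C@H]2CO[Si](C(C)C)(C(C)C)C(C)C)ccc1OCc1ccccc1 | intermediate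
42 | target as bis-benzyl ether of the two phenols | COc1cc(C[C@H]2CO[C@@H](c3cc(OC)c4c(c3)[C@@H](CO)[C@H](c3cc(OC)c5c(c3)[C@H](CO)[C@@H](c3ccc(OCc6ccccc6)c(OC)c3)O5)O4)[C@H]2CO)ccc1OCc1ccccc1 | intermediate
43 | CNP0395728.1: oxolane (2R,3R,4R), inner dihydrobenzofuran (2R,3S), outer dihydrobenzofuran (2S,3R) | COc1cc(C[C@H]2CO[C@@H](c3cc(OC)c4c(c3)[C@@H](CO)[C@H](c3cc(OC)c5c(c3)[C@H](CO)[C@@H](c3ccc(O)c(OC)c3)O5)O4)[C@H]2CO)ccc1O | target

Total step count: 27. Longest linear sequence: 23 steps (1–6, 8–15, 19–27).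

Steps most likely to fail

Step 25. The copper-mediated closures may stall at the doubly ortho-flanked C–Br bonds, with protodebromination taking over. A TIPS group may also migrate from a primary to a neighbouring secondary oxygen at 110 °C, after which the ring closes through the wrong oxygen. The fallback sets out from 39 and runs the closures in two stages with a different metal. K2CO3 in MeCN at 50 °C closes only the oxolane and gives the oxolane diol 40, which is isolated (no compound outside the list is made: F0). Both dihydrofuran rings are then closed at 80 °C with Pd(OAc)2, 2-(di-tert-butylphosphino)-1,1'-binaphthyl and Cs2CO3 in toluene. Oxidative addition to zerovalent palladium tolerates hindered, electron-rich aryl bromides, and the bulky ligand favours C–O reductive elimination over β-hydride loss. The fallback comes back to the route at 41.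

Step 19. The magnesium-catalysed aldol may give low conversion or poor facial control with the β-branched, ester-bearing imide, through retro-aldol equilibration before silyl capture. The fallback sets out from 33 and 28 and uses the stoichiometric boron enolate of 33 (n-Bu2BOTf, i-Pr2NEt, CH2Cl2). It is added at −78 °C to aldehyde 28 precomplexed with Et2AlCl, a Lewis-acid-promoted open-transition-state aldol that is expected to give the same anti diastereomer. This gives the free anti-aldol imide F1, which is silylated with Me3SiCl and imidazole and comes back to the route at 34.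

Step 27. Once the benzyl ethers are gone, over-reduction may cleave the benzylic C2–O1, C2'–O1' or C2''–O1'' bonds. The fallback sets out from 42 and removes the benzyl groups by Lewis-acid-mediated transfer to a cation scavenger instead of hydrogen: BCl3 with pentamethylbenzene in CH2Cl2 at −78 °C. It gives 43 directly (no compound outside the list is made: F0).

Further compounds
F0 | step 25 | none | none
F1 | step 19 | (4R)-4-benzyl-3-[(2S,3R)-2-[(2R)-1-tert-butoxy-1-oxo-3-Ar-propan-2-yl]-3-hydroxy-3-RB-propanoyl]oxazolidin-2-one | O=C(N1[C@H](Cc2ccccc2)COC1=O)[C@@H]([C@@H](Cc1ccc(OCc2ccccc2)c(OC)c1)C(=O)OC(C)(C)C)[C@@H](O)c1cc(OC)c(Br)c(c1)[C@@H](CO[Si](C(C)C)(C(C)C)C(C)C)[C@@H](O[Si](CC)(CC)CC)c1cc(OC)c(Br)c(c1)[C@H](CO[Si](C(C)C)(C(C)C)C(C)C)[C@H](O[Si](CC)(CC)CC)c1ccc(OCc2ccccc2)c(OC)c1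
F0 | step 27 | none | none
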